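**Assumption:** the SMILES contains no stereocentre and no stereogenic double bond, so the target is achiral and no enantiomer question arises. The transient stereocentres in 9–18 are carried as racemates or diastereomer mixtures, and all of them are erased in step 10.

## Retrosynthetic overview
1. Target 21 comes from bis-benzyl ether 20 by hydrogenolysis. 20 comes from benzylidene-cyclohexenone 18 by isoaromatisation, so ring A stays non-aromatic until the end and the OMe/OH pattern is fixed early.
2. Key C–C bond (ring A carbon to the ArCH2 carbon): intermolecular aldol of the alpha'-lithium enolate of 3-methoxycyclohexenone 13 with 4-(benzyloxy)benzaldehyde 14, then dehydration.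
3. 13 comes from the symmetric 5-substituted cyclohexane-1,3-dione 12, which comes from a Michael–Claisen annulation of enone 7 with dimethyl malonate 8.
4. 7 comes from aldehyde 5 by Wittig olefination. 5 comes from 3,4-dihydrocoumarin 1, which supplies ring B and the tether carbons.
5. Ring order: rings B and C are bought as arenes. Ring A is the only ring built (step 5), and it is aromatised last (step 10).

## Route

Step 1
Reactants: 1 3,4-dihydrocoumarin
Product: 2 2-(3-hydroxypropyl)phenol
Conditions: LiAlH4, THF, 0 °C to rt; then 1 M HCl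
Reagents that add atoms: none
Why: Lactone reduction with LiAlH4 delivers two hydrides to the acyl carbon and releases the phenoxide, giving the phenol/primary alcohol pair without forming a stereocentre.

Step 2
Reactants: 2 2-(3-hydroxypropyl)phenol; 3 benzyl bromide
Product: 4 3-[2-(benzyloxy)phenyl]propan-1-ol
Conditions: BnBr, K2CO3, acetone, reflux
Reagents that add atoms: benzyl bromide (3), BrCc1ccccc1
Why: In this Williamson ether synthesis K2CO3 deprotonates only the phenol (pKa about 10) and not the primary alcohol (pKa about 16), so the benzylation is chemoselective.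

Step 3
Reactants: 4 3-[2-(benzyloxy)phenyl]propan-1-ol
Product: 5 3-[2-(benzyloxy)phenyl]propanal
Conditions: TEMPO (10 mol %), PhI(OAc)2, CH2Cl2, rt
Reagents that add atoms: none
Why: The TEMPO/PhI(OAc)2 oxoammonium oxidation stops at the aldehyde in the absence of water and leaves the benzyl aryl ether untouched.

Step 4
Reactants: 5 3-[2-(benzyloxy)phenyl]propanal; 6 1-(triphenylphosphoranylidene)propan-2-one
Product: 7 (3E)-6-[2-(benzyloxy)phenyl]hex-3-en-2-one
Conditions: Ph3P=CHC(O)CH3, toluene, 80 °C
Reagents that add atoms: 1-(triphenylphosphoranylidene)propan-2-one (6), CC(=O)C=P(c1ccccc1)(c1ccccc1)c1ccccc1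
Why: Wittig olefination with a stabilised, barely basic acyl ylide gives the (E)-enone selectively and does not enolise the aliphatic aldehyde.

Step 5
Reactants: 7 (3E)-6-[2-(benzyloxy)phenyl]hex-3-en-2-one; 8 dimethyl malonate
Product: 10 methyl 6-{2-[2-(benzyloxy)phenyl]ethyl}-2,4-dioxocyclohexane-1-carboxylate, via Michael adduct 9 (not isolated)
Conditions: NaOMe, MeOH, reflux; then 1 M HCl, 0 °C
Reagents that add atoms: dimethyl malonate (8), COC(=O)CC(=O)OC
Why: Intermolecular Michael addition of the malonate anion to the beta-alkyl enone is followed by an intramolecular Claisen (Dieckmann-type) condensation of the methyl-ketone enolate onto one ester, driven by formation of the stabilised 1,3-dione enolate, and the two new stereocentres form as a racemic mixture that is erased later.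

Step 6
Reactants: 10 methyl 6-{2-[2-(benzyloxy)phenyl]ethyl}-2,4-dioxocyclohexane-1-carboxylate
Product: 12 5-{2-[2-(benzyloxy)phenyl]ethyl}cyclohexane-1,3-dione, via beta-keto acid 11 (not isolated)
Conditions: 2 M NaOH aq, 90 °C; then HCl to pH 2, 90 °C
Reagents that add atoms: none
Why: Saponification followed by thermal decarboxylation of the beta-keto acid is the standard end of the cyclohexane-1,3-dione synthesis, the benzyl aryl ether tolerates hot dilute acid and base, and the product is achiral.

Step 7
Reactants: 12 5-{2-[2-(benzyloxy)phenyl]ethyl}cyclohexane-1,3-dione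
Product: 13 5-{2-[2-(benzyloxy)phenyl]ethyl}-3-methoxycyclohex-2-en-1-one (racemic)
Conditions: HC(OMe)3, TsOH·H2O (5 mol %), MeOH, rt
Reagents that add atoms: methanol, CO; trimethyl orthoformate, COC(OC)OC (either one delivers the OCH3 group)
Why: Acid-catalysed enol etherification of the vinylogous acid can give only one constitutional isomer because 12 is symmetric, so this step decides which ring A oxygen becomes OMe, and C5 becomes a racemic stereocentre that is erased in step 10.

Step 8 (key step)
Reactants: 13 5-{2-[2-(benzyloxy)phenyl]ethyl}-3-methoxycyclohex-2-en-1-one; 14 4-(benzyloxy)benzaldehyde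
Product: 16 5-{2-[2-(benzyloxy)phenyl]ethyl}-6-{[4-(benzyloxy)phenyl](hydroxy)methyl}-3-methoxycyclohex-2-en-1-one, via lithium dienolate 15 (not isolated)
Conditions: LiN(iPr)2 (commercial solution, 1.1 equiv), THF, −78 °C; then 14, −78 °C; AcOH quench at −78 °C
Reagents that add atoms: 4-(benzyloxy)benzaldehyde (14), O=Cc1ccc(OCc2ccccc2)cc1
Why: Kinetic alpha'-deprotonation of the vinylogous ester (Stork–Danheiser regiochemistry) gives the cross-conjugated C6 dienolate, which adds to the non-enolisable aldehyde in an intermolecular aldol addition, mainly anti to the C5 side chain and as a mixture of carbinol epimers, which does not matter because all three stereocentres are erased in steps 9 and 10.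

Step 9
Reactants: 16 aldol adduct
Product: 18 (6E)-6-{[4-(benzyloxy)phenyl]methylidene}-5-{2-[2-(benzyloxy)phenyl]ethyl}-3-methoxycyclohex-2-en-1-one, via aldol acetate 17 (not isolated)
Conditions: Ac2O, Et3N, DMAP (cat.), CH2Cl2, rt; then DBU, rt
Reagents that add atoms: none
Why: Acetylation turns the carbinol into a leaving group and DBU triggers an E1cB elimination through the C6 enolate, completing the aldol condensation and giving the conjugated (E)-benzylidene ketone with the aryl group anti to the carbonyl.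

Step 10
Reactants: 18 benzylidene cyclohexenone
Product: 20 2-{[4-(benzyloxy)phenyl]methyl}-3-{2-[2-(benzyloxy)phenyl]ethyl}-5-methoxyphenol, via cross-conjugated dienone 19 (not isolated)
Conditions: RhCl3·3H2O (10 mol %), degassed MeOH/toluene 3:1, 85 °C, sealed tube
Reagents that add atoms: none
Why: A rhodium hydride formed from RhCl3·3H2O and the alcohol moves the exocyclic C=C into the ring by hydrometalation and beta-hydride elimination at C5–H, the resulting dienone 19 is the keto tautomer of the phenol and enolises irreversibly (isoaromatisation), MeOH makes any alkoxy exchange at the vinylogous ester degenerate, and the last stereocentre disappears.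

Step 11
Reactants: 20 bis-benzyl ether
Product: 21 2-[(4-hydroxyphenyl)methyl]-3-[2-(2-hydroxyphenyl)ethyl]-5-methoxyphenol (target)
Conditions: H2 (1 atm), Pd/C (10 wt % Pd), EtOAc/MeOH, rt
Reagents that add atoms: none
Why: Catalytic hydrogenolysis cleaves both benzyl aryl ethers, while the diarylmethane and bibenzyl C–C bonds, the aryl methyl ether and the arenes are inert under these conditions.

## Compound list
1 | 3,4-dihydrocoumarin (chroman-2-one) | O=C1CCc2ccccc2O1 | starting material
2 | 2-(3-hydroxypropyl)phenol | OCCCc1ccccc1O | intermediate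
3 | benzyl bromide | BrCc1ccccc1 | starting material
4 | 3-[2-(benzyloxy)phenyl]propan-1-ol | OCCCc1ccccc1OCc1ccccc1 | intermediate
5 | 3-[2-(benzyloxy)phenyl]propanal | O=CCCc1ccccc1OCc1ccccc1 | intermediate
6 | 1-(triphenylphosphoranylidene)propan-2-one | CC(=O)C=P(c1ccccc1)(c1ccccc1)c1ccccc1 | starting material
7 | (3E)-6-[2-(benzyloxy)phenyl]hex-3-en-2-one | CC(=O)/C=C/CCc1ccccc1OCc1ccccc1 | intermediate
8 | dimethyl malonate | COC(=O)CC(=O)OC | starting material
9 | dimethyl 2-{1-[2-(benzyloxy)phenyl]-5-oxohexan-3-yl}propanedioate (racemic) | COC(=O)C(C(=O)OC)C(CCc1ccccc1OCc1ccccc1)CC(C)=O | intermediate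
10 | methyl 6-{2-[2-(benzyloxy)phenyl]ethyl}-2,4-dioxocyclohexane-1-carboxylate (racemic, drawn as the diketo tautomer) | COC(=O)C1C(=O)CC(=O)CC1CCc1ccccc1OCc1ccccc1 | intermediate
11 | 6-{2-[2-(benzyloxy)phenyl]ethyl}-2,4-dioxocyclohexane-1-carboxylic acid (racemic) | OC(=O)C1C(=O)CC(=O)CC1CCc1ccccc1OCc1ccccc1 | intermediate
12 | 5-{2-[2-(benzyloxy)phenyl]ethyl}cyclohexane-1,3-dione | O=C1CC(=O)CC(CCc2ccccc2OCc2ccccc2)C1 | intermediate
13 | 5-{2-[2-(benzyloxy)phenyl]ethyl}-3-methoxycyclohex-2-en-1-one (racemic) | COC1=CC(=O)CC(CCc2ccccc2OCc2ccccc2)C1 | intermediate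
14 | 4-(benzyloxy)benzaldehyde | O=Cc1ccc(OCc2ccccc2)cc1 | starting material
15 | lithium 3-{2-[2-(benzyloxy)phenyl]ethyl}-5-methoxycyclohexa-1,5-dien-1-olate (racemic) | [Li+].[O-]C1=CC(CCc2ccccc2OCc2ccccc2)CC(OC)=C1 | intermediate
16 | 5-{2-[2-(benzyloxy)phenyl]ethyl}-6-{[4-(benzyloxy)phenyl](hydroxy)methyl}-3-methoxycyclohex-2-en-1-one (racemic, mainly 5,6-trans, carbinol epimers) | COC1=CC(=O)C(C(O)c2ccc(OCc3ccccc3)cc2)C(CCc2ccccc2OCc2ccccc2)C1 | intermediate
17 | [4-(benzyloxy)phenyl](6-{2-[2-(benzyloxy)phenyl]ethyl}-4-methoxy-2-oxocyclohex-3-en-1-yl)methyl acetate (racemic, epimer mixture) | COC1=CC(=O)C(C(OC(C)=O)c2ccc(OCc3ccccc3)cc2)C(CCc2ccccc2OCc2ccccc2)C1 | intermediate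
18 | (6E)-6-{[4-(benzyloxy)phenyl]methylidene}-5-{2-[2-(benzyloxy)phenyl]ethyl}-3-methoxycyclohex-2-en-1-one (racemic) | COC1=CC(=O)/C(=C/c2ccc(OCc3ccccc3)cc2)C(CCc2ccccc2OCc2ccccc2)C1 | intermediate
19 | 2-{[4-(benzyloxy)phenyl]methyl}-3-{2-[2-(benzyloxy)phenyl]ethyl}-5-methoxycyclohexa-2,5-dien-1-one | COC1=CC(=O)C(Cc2ccc(OCc3ccccc3)cc2)=C(CCc2ccccc2OCc2ccccc2)C1 | intermediate
20 | 2-{[4-(benzyloxy)phenyl]methyl}-3-{2-[2-(benzyloxy)phenyl]ethyl}-5-methoxyphenol | COc1cc(O)c(Cc2ccc(OCc3ccccc3)cc2)c(CCc2ccccc2OCc2ccccc2)c1 | intermediate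
21 | 2-[(4-hydroxyphenyl)methyl]-3-[2-(2-hydroxyphenyl)ethyl]-5-methoxyphenol (achiral) | COc1cc(O)c(Cc2ccc(O)cc2)c(CCc2ccccc2O)c1 | target

## Summary
Total step count: 11.
Longest linear sequence: 11 steps (1 to 21).

**Three steps most likely to fail, each with one fallback**

**Step 10 (isoaromatisation).** The rhodium hydride may be slow at the hindered trisubstituted benzylidene, or the vinylogous ester may suffer under the conditions.
- The fallback sets out from 16 and comes back at 20. It replaces the redox-neutral isomerisation by an oxidative aromatisation followed by deoxygenation.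
- Dess–Martin oxidation of the carbinol gives the beta-diketone 6-[4-(benzyloxy)benzoyl]-5-{2-[2-(benzyloxy)phenyl]ethyl}-3-methoxycyclohex-2-en-1-one F1.
- PhSeCl/pyridine in CH2Cl2 selenenylates the doubly activated C6 to give the selenide F2, and H2O2 oxidises it to the selenoxide F3.
- Syn-elimination from F3 can only take the C5–H, because C6 carries no other beta-hydrogen. This gives the acyl dienone F4, which enolises to the 2-hydroxybenzophenone F5.
- Ionic hydrogenation (Et3SiH, TFA, CH2Cl2) then passes through the diarylcarbinol F6 and delivers 20.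

**Step 8 (aldol addition).** The lithium aldolate can revert by retro-aldol, or the enolate can equilibrate by proton transfer.
- The fallback sets out from 13 and comes back at 16.
- The dienolate 15 is trapped with Me3SiCl and isolated as the silyl dienol ether [(3-{2-[2-(benzyloxy)phenyl]ethyl}-5-methoxycyclohexa-1,5-dien-1-yl)oxy]trimethylsilane F7.
- F7 is then joined to 14 in a BF3·OEt2-promoted Mukaiyama aldol reaction at −78 °C. This is irreversible, and the diene can only react at its C6 terminus.

**Step 5 (Michael–Claisen annulation).** The enone may deconjugate or oligomerise under NaOMe before the malonate adds.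
- The fallback sets out from 5 and comes back at 10. It reverses the donor and acceptor roles.
- Wittig reaction of 5 with Ph3P=CHCO2Me gives methyl (2E)-5-[2-(benzyloxy)phenyl]pent-2-enoate F8.
- Methyl acetoacetate with NaOMe in MeOH adds to F8 in a Michael reaction to give dimethyl 2-acetyl-3-{2-[2-(benzyloxy)phenyl]ethyl}pentanedioate F9.
- The acetyl methyl group of F9 closes onto the terminal ester (Dieckmann-type Claisen) and gives the same keto ester 10.

## Further compounds
F1 | step 10 | 6-[4-(benzyloxy)benzoyl]-5-{2-[2-(benzyloxy)phenyl]ethyl}-3-methoxycyclohex-2-en-1-one | COC1=CC(=O)C(C(=O)c2ccc(OCc3ccccc3)cc2)C(CCc2ccccc2OCc2ccccc2)C1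
F2 | step 10 | 6-[4-(benzyloxy)benzoyl]-5-{2-[2-(benzyloxy)phenyl]ethyl}-3-methoxy-6-(phenylselanyl)cyclohex-2-en-1-one | COC1=CC(=O)C([Se]c2ccccc2)(C(=O)c2ccc(OCc3ccccc3)cc2)C(CCc2ccccc2OCc2ccccc2)C1
F3 | step 10 | 6-[4-(benzyloxy)benzoyl]-5-{2-[2-(benzyloxy)phenyl]ethyl}-3-methoxy-6-(phenylseleninyl)cyclohex-2-en-1-one | COC1=CC(=O)C([Se](=O)c2ccccc2)(C(=O)c2ccc(OCc3ccccc3)cc2)C(CCc2ccccc2OCc2ccccc2)C1
F4 | step 10 | 2-[4-(benzyloxy)benzoyl]-3-{2-[2-(benzyloxy)phenyl]ethyl}-5-methoxycyclohexa-2,5-dien-1-one | COC1=CC(=O)C(C(=O)c2ccc(OCc3ccccc3)cc2)=C(CCc2ccccc2OCc2ccccc2)C1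
F5 | step 10 | [4-(benzyloxy)phenyl](2-{2-[2-(benzyloxy)phenyl]ethyl}-6-hydroxy-4-methoxyphenyl)methanone | COc1cc(O)c(C(=O)c2ccc(OCc3ccccc3)cc2)c(CCc2ccccc2OCc2ccccc2)c1
F6 | step 10 | 2-{[4-(benzyloxy)phenyl](hydroxy)methyl}-3-{2-[2-(benzyloxy)phenyl]ethyl}-5-methoxyphenol | COc1cc(O)c(C(O)c2ccc(OCc3ccccc3)cc2)c(CCc2ccccc2OCc2ccccc2)c1
F7 | step 8 | [(3-{2-[2-(benzyloxy)phenyl]ethyl}-5-methoxycyclohexa-1,5-dien-1-yl)oxy]trimethylsilane | COC1=CC(O[Si](C)(C)C)=CC(CCc2ccccc2OCc2ccccc2)C1
F8 | step 5 | methyl (2E)-5-[2-(benzyloxy)phenyl]pent-2-enoate | COC(=O)/C=C/CCc1ccccc1OCc1ccccc1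
F9 | step 5 | dimethyl 2-acetyl-3-{2-[2-(benzyloxy)phenyl]ethyl}pentanedioate | COC(=O)CC(CCc1ccccc1OCc1ccccc1)C(C(C)=O)C(=O)OC
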